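**Retrosynthetic overview**
1. Target 25 ⇐ reagent-controlled epoxidation of the E-alkene of 24; exocyclic methylene ⇐ ketone 23; each hydroxyl is propanoylated as soon as it is made, so no protecting groups are used.
2. Eleven-membered ring (formed last) ⇐ nickel-catalysed reductive ynal macrocyclisation of 20, joining the aldehyde carbon to the methyl-bearing alkyne carbon.
3. Both arms of 20 ⇐ hydrindenone 11: Mukaiyama–Michael addition then allenylsilane propargylation at C3; α-allylation then oxidative cleavage at C5.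
4. 11 ⇐ semipinacol 1,2-shift of hydroxy mesylate 9: the angular carbon migrates, so the six-membered ring of a Hajos–Parrish hydrindane contracts to the cyclopentane while its five-membered ring expands to the cyclohexanone (second ring event).
5. 9 ⇐ (S)-Hajos–Parrish ketone 5 ⇐ 2-methylcyclopentane-1,3-dione + methyl vinyl ketone (first ring event, proline aldol).

Assumption: silane 15 is taken as a purchasable reagent, and diol 6 is drawn as the expected major allylic epimer of the Luche reduction (the minor one converges at 11).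

**Route**

Step 1
Reactants: 1 2-methylcyclopentane-1,3-dione; 2 but-3-en-2-one (methyl vinyl ketone)
Product: 3 2-methyl-2-(3-oxobutyl)cyclopentane-1,3-dione
Conditions: H2O, AcOH (cat.), 70 °C
Reagents that add atoms: none
Why: Michael addition of the acidic 1,3-dione to the enone; no stereocentre is formed.

Step 2
Reactants: 3 2-methyl-2-(3-oxobutyl)cyclopentane-1,3-dione
Product: 5 (7aS)-7a-methyl-2,3,7,7a-tetrahydro-1H-indene-1,5(6H)-dione [(S)-Hajos–Parrish ketone], via aldol ketol 4 (not isolated)
Conditions: L-proline (3 mol %), DMF, rt; then H2SO4 (cat.), 95 °C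
Reagents that add atoms: none
Why: Hajos–Parrish intramolecular enamine aldol desymmetrises the dione (L-proline sets the 7aS quaternary centre) and acid dehydrates ketol 4.

Step 3
Reactants: 5 (S)-Hajos–Parrish ketone
Product: 6 (1S,5S,7aS)-7a-methyl-2,3,5,6,7,7a-hexahydro-1H-indene-1,5-diol
Conditions: NaBH4, CeCl3·7H2O, MeOH, −20 → 0 °C
Reagents that add atoms: none
Why: Luche reduction; hydride adds 1,2 to both carbonyls from the face opposite the angular methyl, so both hydroxyls are cis to it (C1 is a target centre, C5 is lost in step 7).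

Step 4
Reactants: 6 diol
Product: 7 (1S,5S,7aS)-7a-methyl-2,3,5,6,7,7a-hexahydro-1H-indene-1,5-diyl dipropanoate
Conditions: EtCOCl, pyridine, DMAP (cat.), CH2Cl2, 0 °C → rt
Reagents that add atoms: propanoyl chloride, CCC(=O)Cl
Why: DMAP-catalysed acylation; the C1 ester is a target ester and the allylic C5 ester is the later leaving group.

Step 5
Reactants: 7 dipropanoate
Product: 8 (1S,3aS,4R,5S,7aR)-3a,4-dihydroxy-7a-methyloctahydro-1H-indene-1,5-diyl dipropanoate
Conditions: OsO4 (5 mol %), NMO, acetone/H2O, rt
Reagents that add atoms: N-methylmorpholine N-oxide, C[N+]1([O-])CCOCC1; water, O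
Why: Upjohn syn-dihydroxylation from the face opposite the angular methyl and the allylic ester gives the trans-fused diol whose secondary C4–O bond is equatorial.

Step 6
Reactants: 8 diol
Product: 9 (1S,3aS,4R,5S,7aR)-3a-hydroxy-7a-methyl-4-(methylsulfonyloxy)octahydro-1H-indene-1,5-diyl dipropanoate
Conditions: MsCl, Et3N, CH2Cl2, −20 °C
Reagents that add atoms: methanesulfonyl chloride, CS(=O)(=O)Cl
Why: Selective sulfonylation of the secondary alcohol; the tertiary ring-fusion hydroxyl does not react.

Step 7
Reactants: 9 hydroxy mesylate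
Product: 11 (7S,7aS)-7a-methyl-4-oxo-2,4,5,6,7,7a-hexahydro-1H-inden-7-yl propanoate, via acyloxy ketone 10 (not isolated)
Conditions: Et3Al, CH2Cl2, −78 → 0 °C; then DBU, rt
Reagents that add atoms: none
Why: Semipinacol 1,2-shift (Tsuchihashi–Suzuki type): the aluminium alkoxide pushes the ring bond to the quaternary carbon, which is antiperiplanar to the equatorial mesylate, onto C4 with inversion there and retention at the migrating carbon, so the six-membered ring contracts, the five-membered ring expands to a cyclohexanone and the new ring-fusion H is cis to methyl; DBU then removes propanoate by E1cB.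

Step 8
Reactants: 12 propanal
Product: 13 (Z)-trimethyl(prop-1-en-1-yloxy)silane
Conditions: Me3SiCl, Et3N, DMF, 80 °C; fractional distillation
Reagents that add atoms: chlorotrimethylsilane, C[Si](C)(C)Cl
Why: Silyl enol ether formation under equilibrating conditions gives mainly the Z isomer.

Step 9
Reactants: 11 hydrindenone; 13 (Z)-enol silane
Product: 14 (3S,3aR,7S,7aS)-7a-methyl-4-oxo-3-[(2S)-1-oxopropan-2-yl]octahydro-1H-inden-7-yl propanoate
Conditions: TiCl4, CH2Cl2, −78 °C; aq. NaHCO3
Reagents that add atoms: none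
Why: Mukaiyama–Michael addition: the enol silane attacks C3 of the activated s-cis enone anti to the angular methyl, a synclinal open transition state with the enol C–H between the two ring carbons is expected to set the side-chain centre S, and work-up protonation anti to the new substituent gives the cis ring fusion.

Step 10
Reactants: 14 keto aldehyde; 15 trimethyl(buta-2,3-dien-2-yl)silane
Product: 16 (3S,3aR,7S,7aS)-3-[(2S,3S)-3-hydroxyhept-5-yn-2-yl]-7a-methyl-4-oxooctahydro-1H-inden-7-yl propanoate
Conditions: TiCl4, CH2Cl2, −78 °C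
Reagents that add atoms: none
Why: Danheiser propargylation (SE2' addition of the allenylsilane) takes place at the aldehyde and not at the hindered ketone, and Felkin–Anh attack anti to the ring carbon gives the (S) carbinol syn to the methyl branch.

Step 11
Reactants: 16 keto alcohol
Product: 17 (3S,3aR,7S,7aS)-7a-methyl-4-oxo-3-[(2S,3S)-3-(propanoyloxy)hept-5-yn-2-yl]octahydro-1H-inden-7-yl propanoate
Conditions: EtCOCl, pyridine, DMAP (cat.), CH2Cl2, 0 °C → rt
Reagents that add atoms: propanoyl chloride, CCC(=O)Cl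
Why: Acylation installs the second target ester and removes the hydroxyl that could form a hemiketal with the ketone.

Step 12
Reactants: 17 keto alkyne
Product: 18 (3S,3aR,5R,7S,7aS)-7a-methyl-4-oxo-5-(prop-2-en-1-yl)-3-[(2S,3S)-3-(propanoyloxy)hept-5-yn-2-yl]octahydro-1H-inden-7-yl propanoate
Conditions: allyl acetate, Pd(PPh3)4 (5 mol %), pyrrolidine (30 mol %), DMSO, rt
Reagents that add atoms: allyl acetate, CC(=O)OCC=C
Why: Tsuji–Trost allylation of the catalytically formed pyrrolidine enamine, which forms at the unsubstituted α-carbon C5; the mild amine equilibrates the product to the equatorial allyl epimer (trans to the neighbouring five-membered-ring bond) and leaves the esters intact.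

Step 13
Reactants: 18 allyl ketone
Product: 20 (3S,3aR,5S,7S,7aS)-7a-methyl-4-oxo-5-(2-oxoethyl)-3-[(2S,3S)-3-(propanoyloxy)hept-5-yn-2-yl]octahydro-1H-inden-7-yl propanoate, via diol 19 (not isolated)
Conditions: OsO4 (2 mol %), NaIO4, 2,6-lutidine, dioxane/H2O, rt
Reagents that add atoms: sodium periodate, [Na+].[O-]I(=O)(=O)=O; water, O
Why: Johnson–Lemieux oxidative cleavage of the monosubstituted alkene; the internal alkyne is inert to OsO4 under these conditions.

Step 14
Reactants: 20 keto ynal
Product: 22 macrocyclic (E)-allylic alcohol (11-membered ring; new carbinol R), via silyl ether 21 (not isolated)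
Conditions: Ni(cod)2 (20 mol %), trans-1,3-bis(2,4,6-trimethylphenyl)-4,5-diphenylimidazolidin-2-ylidene (20 mol %, from its tetrafluoroborate salt and KOtBu; enantiomer chosen for the R carbinol of 22), Et3SiH, THF, 0.005 M (slow addition), 40 °C; then 1 M HCl, THF
Reagents that add atoms: none
Why: Proposed new method: a zerovalent-nickel/chiral carbene catalyst couples the aldehyde and the methyl-capped alkyne by oxidative cyclisation to an oxanickelacyclopentene (the compact carbene places the small methyl terminus next to the carbonyl, so the C–C bond forms at the methyl-bearing carbon and both alkyne carbons end in the ring), σ-bond metathesis with Et3SiH and reductive elimination give syn H/C addition and hence the E-alkene, and the C2-symmetric ligand rather than the substrate is meant to fix the carbinol as R; the closest known reactions are the nickel-catalysed reductive ynal macrocyclisation with achiral ligands and the intermolecular enantioselective alkyne–aldehyde reductive coupling.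

Step 15
Reactants: 22 macrocyclic allylic alcohol
Product: 23 macrocyclic keto tripropanoate
Conditions: EtCOCl, pyridine, DMAP (cat.), CH2Cl2, 0 °C
Reagents that add atoms: propanoyl chloride, CCC(=O)Cl
Why: Acylation of the open hydroxy ketone installs the third target ester and prevents transannular hemiketal formation before methylenation.

Step 16
Reactants: 23 keto tripropanoate
Product: 24 methylene tripropanoate (ketone replaced by C=CH2)
Conditions: Zn, CH2Br2, TiCl4, THF/CH2Cl2, 0 °C → rt
Reagents that add atoms: dibromomethane, BrCBr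
Why: Lombardo methylenation; the non-basic titanium methylene reagent converts the hindered ketone, tolerates the three esters and does not epimerise the two α-centres.

Step 17
Reactants: 24 methylene tripropanoate
Product: 25 CNP0332420.1
Conditions: 1,2:4,5-di-O-isopropylidene-β-L-erythro-2,3-hexodiulo-2,6-pyranose (ent-Shi ketone, 30 mol %), KHSO5 (as 2KHSO5·KHSO4·K2SO4), K2CO3, Bu4NHSO4, MeCN/dimethoxymethane/aq. buffer pH 10.5, 0 °C
Reagents that add atoms: potassium peroxymonosulfate, [K+].[O-]S(=O)(=O)OO
Why: Shi epoxidation: the chiral dioxirane transfers oxygen through a spiro transition state to the E-trisubstituted alkene (the hindered 1,1-disubstituted methylene is a poor substrate), and the L-fructose-derived catalyst is the enantiomer predicted to give the (S)-CH/(R)-C(CH3) epoxide.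

**Compound list**
1 | 2-methylcyclopentane-1,3-dione | CC1C(=O)CCC1=O | starting material
2 | but-3-en-2-one (methyl vinyl ketone) | CC(=O)C=C | starting material
3 | 2-methyl-2-(3-oxobutyl)cyclopentane-1,3-dione | CC(=O)CCC1(C)C(=O)CCC1=O | intermediate
4 | (3aS,7aS)-3a-hydroxy-7a-methylhexahydro-1H-indene-1,5(4H)-dione | O=C1CC[C@]2(O)CC(=O)CC[C@]12C | intermediate
5 | (7aS)-7a-methyl-2,3,7,7a-tetrahydro-1H-indene-1,5(6H)-dione | O=C1CCC2=CC(=O)CC[C@]12C | intermediate
6 | (1S,5S,7aS)-7a-methyl-2,3,5,6,7,7a-hexahydro-1H-indene-1,5-diol | C1C[C@H](O)[C@@]2(C)CC[C@H](O)C=C12 | intermediate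
7 | (1S,5S,7aS)-7a-methyl-2,3,5,6,7,7a-hexahydro-1H-indene-1,5-diyl dipropanoate | C1C[C@H](OC(=O)CC)[C@@]2(C)CC[C@H](OC(=O)CC)C=C12 | intermediate
8 | (1S,3aS,4R,5S,7aR)-3a,4-dihydroxy-7a-methyloctahydro-1H-indene-1,5-diyl dipropanoate | C1C[C@H](OC(=O)CC)[C@@]2(C)CC[C@H](OC(=O)CC)[C@@H](O)[C@]12O | intermediate
9 | (1S,3aS,4R,5S,7aR)-3a-hydroxy-7a-methyl-4-(methylsulfonyloxy)octahydro-1H-indene-1,5-diyl dipropanoate | C1C[C@H](OC(=O)CC)[C@@]2(C)CC[C@H](OC(=O)CC)[C@@H](OS(C)(=O)=O)[C@]12O | intermediate
10 | (3S,3aS,7S,7aS)-7a-methyl-4-oxooctahydro-1H-indene-3,7-diyl dipropanoate (cis-fused) | O=C1CC[C@H](OC(=O)CC)[C@@]2(C)CC[C@H](OC(=O)CC)[C@@H]12 | intermediate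
11 | (7S,7aS)-7a-methyl-4-oxo-2,4,5,6,7,7a-hexahydro-1H-inden-7-yl propanoate | O=C1CC[C@H](OC(=O)CC)[C@@]2(C)CCC=C12 | intermediate
12 | propanal | CCC=O | starting material
13 | (Z)-trimethyl(prop-1-en-1-yloxy)silane | C/C=C\O[Si](C)(C)C | intermediate
14 | (3S,3aR,7S,7aS)-7a-methyl-4-oxo-3-[(2S)-1-oxopropan-2-yl]octahydro-1H-inden-7-yl propanoate | O=C1CC[C@H](OC(=O)CC)[C@@]2(C)CC[C@@H]([C@H](C)C=O)[C@@H]12 | intermediate
15 | trimethyl(buta-2,3-dien-2-yl)silane [1-methyl-1-(trimethylsilyl)allene] | C=C=C(C)[Si](C)(C)C | starting material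
16 | (3S,3aR,7S,7aS)-3-[(2S,3S)-3-hydroxyhept-5-yn-2-yl]-7a-methyl-4-oxooctahydro-1H-inden-7-yl propanoate | O=C1CC[C@H](OC(=O)CC)[C@@]2(C)CC[C@@H]([C@H](C)[C@@H](O)CC#CC)[C@@H]12 | intermediate
17 | (3S,3aR,7S,7aS)-7a-methyl-4-oxo-3-[(2S,3S)-3-(propanoyloxy)hept-5-yn-2-yl]octahydro-1H-inden-7-yl propanoate | O=C1CC[C@H](OC(=O)CC)[C@@]2(C)CC[C@@H]([C@H](C)[C@@H](OC(=O)CC)CC#CC)[C@@H]12 | intermediate
18 | (3S,3aR,5R,7S,7aS)-7a-methyl-4-oxo-5-(prop-2-en-1-yl)-3-[(2S,3S)-3-(propanoyloxy)hept-5-yn-2-yl]octahydro-1H-inden-7-yl propanoate | O=C1[C@H](CC=C)C[C@H](OC(=O)CC)[C@@]2(C)CC[C@@H]([C@H](C)[C@@H](OC(=O)CC)CC#CC)[C@@H]12 | intermediate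
19 | 5-(2,3-dihydroxypropyl) analogue of 18 (both carbinol epimers) | O=C1[C@H](CC(O)CO)C[C@H](OC(=O)CC)[C@@]2(C)CC[C@@H]([C@H](C)[C@@H](OC(=O)CC)CC#CC)[C@@H]12 | intermediate
20 | (3S,3aR,5S,7S,7aS)-7a-methyl-4-oxo-5-(2-oxoethyl)-3-[(2S,3S)-3-(propanoyloxy)hept-5-yn-2-yl]octahydro-1H-inden-7-yl propanoate | O=C1[C@H](CC=O)C[C@H](OC(=O)CC)[C@@]2(C)CC[C@@H]([C@H](C)[C@@H](OC(=O)CC)CC#CC)[C@@H]12 | intermediate
21 | triethylsilyl ether of 22 | O=C1[C@H]2C[C@H](OC(=O)CC)[C@@]3(C)CC[C@@H]([C@H](C)[C@@H](OC(=O)CC)C/C=C(\C)[C@H](O[Si](CC)(CC)CC)C2)[C@@H]13 | intermediate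
22 | macrocyclic keto alcohol: cis-hydrindan-4-one bridged from C3 to C5 by CH(CH3)–CH(OCOEt)–CH2–CH=C(CH3)–CH(OH)–CH2 (bridge centres S, S, R; E-alkene), 7-propanoate | O=C1[C@H]2C[C@H](OC(=O)CC)[C@@]3(C)CC[C@@H]([C@H](C)[C@@H](OC(=O)CC)C/C=C(\C)[C@H](O)C2)[C@@H]13 | intermediate
23 | propanoate of 22 (macrocyclic keto tripropanoate) | O=C1[C@H]2C[C@H](OC(=O)CC)[C@@]3(C)CC[C@@H]([C@H](C)[C@@H](OC(=O)CC)C/C=C(\C)[C@H](OC(=O)CC)C2)[C@@H]13 | intermediate
24 | 4-methylene analogue of 23 (methylene tripropanoate) | C=C1[C@H]2C[C@H](OC(=O)CC)[C@@]3(C)CC[C@@H]([C@H](C)[C@@H](OC(=O)CC)C/C=C(\C)[C@H](OC(=O)CC)C2)[C@@H]13 | intermediate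
25 | CNP0332420.1 (epoxide of 24; epoxide CH is S, epoxide C–CH3 is R) | C=C1[C@H]2C[C@H](OC(=O)CC)[C@@]3(C)CC[C@@H]([C@H](C)[C@@H](OC(=O)CC)C[C@@H]4O[C@@]4(C)[C@H](OC(=O)CC)C2)[C@@H]13 | target

**Step count and risks**

Total step count: 17. Longest linear sequence: 16 (steps 1–7 and 9–17; step 8 is a one-step side branch).

The three steps most likely to fail:

Step 9. The hindered trisubstituted enone may react slowly, and the configuration of the methyl-bearing side-chain centre rests on a transition-state preference that is not secured.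

Step 14. This is the proposed new method; ligand control of the carbinol centre and the endocyclic regiochemistry in an 11-membered ring are both unproven. The fallback uses known chemistry, sets out from 20 and returns to 22. The ring is closed with the achiral system Ni(cod)2/PBu3/Et3B (toluene, 60 °C, high dilution), which gives 22 together with its carbinol epimer F1. Dess–Martin periodinane converts the mixture into enone F2. Reduction with (S)-2-methyl-CBS-oxazaborolidine and catecholborane at −78 °C then sets the R carbinol by reagent control and gives 22.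

Step 17. The catalyst-preferred alkene face may be the transannularly shielded one, and the allylic ester slows the wanted alkene relative to the exocyclic methylene. The fallback sets out from 23 and returns to 25, changing both the order and the source of stereocontrol. Dimethyldioxirane (acetone, 0 °C) epoxidises the only alkene of 23 from the peripheral face to give epoxy ketone F3. Wittig methylenation with Ph3P=CH2 (from Ph3PCH3Br and KHMDS, toluene, 60 °C), which spares esters and the epoxide, then gives 25.

**Further compounds**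
F1 | step 14 | carbinol epimer of 22 (new centre S) | O=C1[C@H]2C[C@H](OC(=O)CC)[C@@]3(C)CC[C@@H]([C@H](C)[C@@H](OC(=O)CC)C/C=C(\C)[C@@H](O)C2)[C@@H]13
F2 | step 14 | macrocyclic (E)-enone from oxidation of 22 and F1 | O=C1[C@H]2C[C@H](OC(=O)CC)[C@@]3(C)CC[C@@H]([C@H](C)[C@@H](OC(=O)CC)C/C=C(\C)C(=O)C2)[C@@H]13
F3 | step 17 | epoxy ketone (25 with C=O in place of C=CH2) | O=C1[C@H]2C[C@H](OC(=O)CC)[C@@]3(C)CC[C@@H]([C@H](C)[C@@H](OC(=O)CC)C[C@@H]4O[C@@]4(C)[C@H](OC(=O)CC)C2)[C@@H]13
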